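**Plan**
- Retrosynthetic cuts: five O-benzyl groups and the C2' O-methyl come off; ring C is cut at C1'–C6' (aldol) and unfolds into a 4-pyranone on the CH2 at naphthalene C1; the pyranone goes back to a naphthalene-1-acetic acid and 4-methoxybut-3-en-2-one; ring B is cut at C1–C8a (arene-to-ketone cyclodehydration); the resulting 3,5-dioxohexanoate is cut at its C4–C5 (acyl) and C4–benzyl bonds.
- Forward order: ring A is bought as 2,6-dimethoxyphenol; the chain is joined by γ-alkylation and γ-acylation of methyl acetoacetate; ring B closes with acid (step 7); the pyranone is attached (steps 10–11); ring C is folded last (step 12); selective O-benzylation, O-methylation and hydrogenolysis finish.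
- Enabling feature: ring C has oxygen on C2' and C4', hydrogen on C6', and C1' bonded to naphthalene C1. This is the pattern of a C1'–C6' 3,5-dioxohexanal whose C1' is the naphthylmethyl CH2, a chain that a 2-substituted 4-pyranone releases with base.
- Stereochemistry: the target has no stereocentre, so nothing has to be set.

Key step: step 12

Remark: the C1–C1' biaryl axis is unspecified in the target and is left uncontrolled; polycarbonyl compounds are drawn as keto forms, and C4 of 9 and 10 is a labile racemic centre. Np stands for 3,6-bis(benzyloxy)-2-[3,4-bis(benzyloxy)benzyl]-5,7-dimethoxynaphthalen-1-yl. Compound 7 is taken as a purchasable building block.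

**Step 1**
Reactants: 1 2,6-dimethoxyphenol
Product: 2 1,3-dimethoxy-2-(methoxymethoxy)benzene
Conditions: MOMCl, iPr2NEt, CH2Cl2, 0 °C to rt
Reagents that add atoms: chloromethyl methyl ether, COCCl
Why: Williamson-type O-alkylation with the reactive α-chloro ether masks the para-directing hydroxyl as an acid-labile acetal, so that the next substitution is steered by the two methoxy groups.

**Step 2**
Reactants: 2 1,3-dimethoxy-2-(methoxymethoxy)benzene
Product: 3 1-bromo-2,4-dimethoxy-3-(methoxymethoxy)benzene
Conditions: NBS (1.0 equiv), MeCN, 0 °C to rt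
Reagents that add atoms: N-bromosuccinimide, O=C1CCC(=O)N1Br
Why: electrophilic aromatic bromination should go to one of the two equivalent carbons ortho to one methoxy and para to the other, as in 1,2,3-trialkoxybenzenes, because the flanked central acetal oxygen is twisted out of conjugation.

**Step 3**
Reactants: 3 1-bromo-2,4-dimethoxy-3-(methoxymethoxy)benzene
Product: 4 ethyl 2-[2,4-dimethoxy-3-(methoxymethoxy)phenyl]acetate
Conditions: BrZnCH2CO2Et (from ethyl bromoacetate, Zn dust, cat. TMSCl), Pd2(dba)3 (2 mol%), XPhos (8 mol%), THF, 60 °C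
Reagents that add atoms: (2-ethoxy-2-oxoethyl)zinc bromide, made from ethyl bromoacetate and zinc, CCOC(=O)C[Zn]Br
Why: Negishi-type coupling of a Reformatsky reagent with the aryl bromide on zerovalent palladium gives the arylacetate under near-neutral conditions that spare the acetal and avoid Claisen self-condensation.

**Step 4**
Reactants: 4 ethyl 2-[2,4-dimethoxy-3-(methoxymethoxy)phenyl]acetate
Product: 5 2-[2,4-dimethoxy-3-(methoxymethoxy)phenyl]-N-methoxy-N-methylacetamide
Conditions: MeNH(OMe)·HCl, iPrMgCl, THF, −20 to 0 °C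
Reagents that add atoms: N,O-dimethylhydroxylamine hydrochloride, CNOC.Cl
Why: aminolysis of the ester by the magnesium amide gives the Weinreb amide, an acyl donor that stops at a stable tetrahedral chelate.

**Step 5**
Reactants: 6 methyl acetoacetate; 7 3,4-bis(benzyloxy)benzyl chloride
Product: 8 methyl 5-[3,4-bis(benzyloxy)phenyl]-3-oxopentanoate
Conditions: NaH, THF, 0 °C; n-BuLi, 0 °C; then 7, 0 °C to rt; 1 M HCl
Reagents that add atoms: none
Why: γ-alkylation of the β-keto ester dianion occurs at the more basic terminal carbanion, and a benzylic chloride is an ideal SN2 partner.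

**Step 6**
Reactants: 8 methyl 5-[3,4-bis(benzyloxy)phenyl]-3-oxopentanoate; 5 2-[2,4-dimethoxy-3-(methoxymethoxy)phenyl]-N-methoxy-N-methylacetamide
Product: 9 methyl 4-[3,4-bis(benzyloxy)benzyl]-6-[2,4-dimethoxy-3-(methoxymethoxy)phenyl]-3,5-dioxohexanoate
Conditions: LiN(iPr)2 (2.2 equiv), THF, −78 to 0 °C; then 5, −78 to −20 °C; aq. HCl
Reagents that add atoms: none
Why: γ-acylation of the β-keto ester dianion by a Weinreb amide (Claisen-type) should give the triketide, since the chelated adduct does not release the acidic product before the quench.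

**Step 7**
Reactants: 9 methyl 4-[3,4-bis(benzyloxy)benzyl]-6-[2,4-dimethoxy-3-(methoxymethoxy)phenyl]-3,5-dioxohexanoate
Product: 11 methyl 2-{2-[3,4-bis(benzyloxy)benzyl]-3,6-dihydroxy-5,7-dimethoxynaphthalen-1-yl}acetate, via free phenol 10 (not isolated)
Conditions: HCl (1.25 M in MeOH), 40 °C; evaporate; TFA/CH2Cl2 (1:4), 0 °C to rt
Reagents that add atoms: none
Why: acid methanolysis frees the phenol, whose para carbon attacks the protonated C3 ketone through a six-membered transition state and loses water (Bradsher-type Friedel–Crafts cyclodehydration of a 1-aryl-2,4-dione to a 2-naphthol); this should outpace five-membered closure by the dibenzyloxybenzyl ring.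

**Step 8**
Reactants: 11 methyl 2-{2-[3,4-bis(benzyloxy)benzyl]-3,6-dihydroxy-5,7-dimethoxynaphthalen-1-yl}acetate
Product: 12 methyl 2-Np-acetate
Conditions: BnBr (2.5 equiv), K2CO3, DMF, rt to 50 °C
Reagents that add atoms: benzyl bromide, BrCc1ccccc1
Why: Williamson etherification of both phenoxides with a reactive benzylic halide is expected to be clean O-alkylation in a dipolar aprotic solvent.

**Step 9**
Reactants: 12 methyl 2-Np-acetate
Product: 13 2-Np-acetic acid
Conditions: LiOH·H2O, THF/MeOH/H2O, rt; then 1 M HCl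
Reagents that add atoms: lithium hydroxide, [Li+].[OH-]
Why: saponification of an unhindered methyl arylacetate leaves benzyl and methyl ethers untouched.

**Step 10**
Reactants: 13 2-Np-acetic acid; 14 (E)-4-methoxybut-3-en-2-one
Product: 16 (1E)-1-methoxy-6-Np-hex-1-ene-3,5-dione, via acid chloride 15 (not isolated)
Conditions: (COCl)2, cat. DMF, CH2Cl2, 0 °C to rt, evaporate; add to 14 (2.2 equiv) + LiN(SiMe3)2 (2.2 equiv), THF, −78 °C; aq. NH4Cl
Reagents that add atoms: none
Why: Claisen-type C-acylation of the kinetic lithium enolate of the vinylogous ester by an acid chloride is the standard entry to 2-substituted 4-pyranones, and the second equivalent of enolate absorbs the acidic proton of the new β-diketone.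

**Step 11**
Reactants: 16 (1E)-1-methoxy-6-Np-hex-1-ene-3,5-dione
Product: 17 2-(Np-methyl)-4H-pyran-4-one
Conditions: TFA, CH2Cl2, rt
Reagents that add atoms: none
Why: acid-catalysed conjugate addition of the enol oxygen to the β-methoxy enone and loss of methanol (addition–elimination cyclodehydration) closes the aromatic 4-pyranone.

**Step 12**
Reactants: 17 2-(Np-methyl)-4H-pyran-4-one
Product: 20 4-Np-benzene-1,3-diol, via dioxohexanal 18 (not isolated), via cyclic aldol 19 (not isolated)
Conditions: Ba(OH)2·8H2O (6 equiv), 1,4-dioxane/H2O (3:1), degassed, 90 °C; then 1 M HCl, rt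
Reagents that add atoms: none
Why: Hydroxide adds to the unsubstituted C6 of the pyranone and the ring opens to the enolised 3,5-dioxohexanal 18; the naphthylmethyl carbon C1' is then deprotonated and adds to the aldehyde carbon C6', and aldol 19 loses water and enolises to the resorcinol. The closest known reaction type is the base-induced opening of 4-pyranones to 1,3,5-tricarbonyl compounds and their intramolecular aldol aromatisation to resorcinols, the classical polyketide model reaction. Ring C closes in a 6-(enolexo)-exo-trig aldol that forms the C1'–C6' bond on a carbon already attached to naphthalene C1, so the crowded biaryl bond is never made by coupling. No stereocentre is created and the new axis is not controlled. The step needs selectivity among three acidic carbons and against retro-Claisen cleavage: only C1' reaches the aldehyde through a six-membered ring, because C3' and C5' would give four-membered rings, and the mild, sparingly soluble Ba(OH)2 should keep hydroxide attack on the chain ketones slow. Any chain that has not cyclised should re-close to 17 on acidification and can be resubmitted.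

**Step 13**
Reactants: 20 4-Np-benzene-1,3-diol
Product: 21 5-(benzyloxy)-2-Np-phenol
Conditions: BnBr (1.05 equiv), K2CO3, acetone, rt
Reagents that add atoms: benzyl bromide, BrCc1ccccc1
Why: Williamson etherification with one equivalent of halide should take the open para hydroxyl, because the ortho hydroxyl is shielded by the twisted, 2-substituted naphthyl group.

**Step 14**
Reactants: 21 5-(benzyloxy)-2-Np-phenol
Product: 22 4-(benzyloxy)-2-methoxy-1-Np-benzene
Conditions: MeI, K2CO3, DMF, rt
Reagents that add atoms: iodomethane, CI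
Why: Williamson methylation of the one remaining phenol works even at a hindered site because the electrophile is small.

**Step 15**
Reactants: 22 4-(benzyloxy)-2-methoxy-1-Np-benzene
Product: 23 2-(3,4-dihydroxybenzyl)-1-(4-hydroxy-2-methoxyphenyl)-5,7-dimethoxynaphthalene-3,6-diol
Conditions: H2 (1 atm), Pd/C (10 wt% palladium on carbon), EtOAc/MeOH, rt, work-up under argon
Reagents that add atoms: none
Why: catalytic hydrogenolysis cleaves all five benzyl aryl ethers while methyl ethers, the diarylmethane CH2 and the naphthalene are inert under these conditions.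

**Compound list**
1 | 2,6-dimethoxyphenol | COc1cccc(OC)c1O | starting material
2 | 1,3-dimethoxy-2-(methoxymethoxy)benzene | COCOc1c(OC)cccc1OC | intermediate
3 | 1-bromo-2,4-dimethoxy-3-(methoxymethoxy)benzene | COCOc1c(OC)ccc(Br)c1OC | intermediate
4 | ethyl 2-[2,4-dimethoxy-3-(methoxymethoxy)phenyl]acetate | CCOC(=O)Cc1ccc(OC)c(OCOC)c1OC | intermediate
5 | 2-[2,4-dimethoxy-3-(methoxymethoxy)phenyl]-N-methoxy-N-methylacetamide | CON(C)C(=O)Cc1ccc(OC)c(OCOC)c1OC | intermediate
6 | methyl acetoacetate | COC(=O)CC(C)=O | starting material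
7 | 3,4-bis(benzyloxy)benzyl chloride | ClCc1ccc(OCc2ccccc2)c(OCc2ccccc2)c1 | starting material
8 | methyl 5-[3,4-bis(benzyloxy)phenyl]-3-oxopentanoate | COC(=O)CC(=O)CCc1ccc(OCc2ccccc2)c(OCc2ccccc2)c1 | intermediate
9 | methyl 4-[3,4-bis(benzyloxy)benzyl]-6-[2,4-dimethoxy-3-(methoxymethoxy)phenyl]-3,5-dioxohexanoate (racemic, enolisable C4) | COC(=O)CC(=O)C(Cc1ccc(OCc2ccccc2)c(OCc2ccccc2)c1)C(=O)Cc1ccc(OC)c(OCOC)c1OC | intermediate
10 | methyl 4-[3,4-bis(benzyloxy)benzyl]-6-(3-hydroxy-2,4-dimethoxyphenyl)-3,5-dioxohexanoate (racemic, not isolated) | COC(=O)CC(=O)C(Cc1ccc(OCc2ccccc2)c(OCc2ccccc2)c1)C(=O)Cc1ccc(OC)c(O)c1OC | intermediate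
11 | methyl 2-{2-[3,4-bis(benzyloxy)benzyl]-3,6-dihydroxy-5,7-dimethoxynaphthalen-1-yl}acetate | COC(=O)Cc1c(Cc2ccc(OCc3ccccc3)c(OCc3ccccc3)c2)c(O)cc2c(OC)c(O)c(OC)cc12 | intermediate
12 | methyl 2-Np-acetate | COC(=O)Cc1c(Cc2ccc(OCc3ccccc3)c(OCc3ccccc3)c2)c(OCc2ccccc2)cc2c(OC)c(OCc3ccccc3)c(OC)cc12 | intermediate
13 | 2-Np-acetic acid | OC(=O)Cc1c(Cc2ccc(OCc3ccccc3)c(OCc3ccccc3)c2)c(OCc2ccccc2)cc2c(OC)c(OCc3ccccc3)c(OC)cc12 | intermediate
14 | (E)-4-methoxybut-3-en-2-one | CO/C=C/C(C)=O | starting material
15 | 2-Np-acetyl chloride (not isolated) | ClC(=O)Cc1c(Cc2ccc(OCc3ccccc3)c(OCc3ccccc3)c2)c(OCc2ccccc2)cc2c(OC)c(OCc3ccccc3)c(OC)cc12 | intermediate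
16 | (1E)-1-methoxy-6-Np-hex-1-ene-3,5-dione | CO/C=C/C(=O)CC(=O)Cc1c(Cc2ccc(OCc3ccccc3)c(OCc3ccccc3)c2)c(OCc2ccccc2)cc2c(OC)c(OCc3ccccc3)c(OC)cc12 | intermediate
17 | 2-(Np-methyl)-4H-pyran-4-one | O=c1ccoc(Cc2c(Cc3ccc(OCc4ccccc4)c(OCc4ccccc4)c3)c(OCc3ccccc3)cc3c(OC)c(OCc4ccccc4)c(OC)cc23)c1 | intermediate
18 | 6-Np-3,5-dioxohexanal (enolised barium salt, not isolated) | O=CCC(=O)CC(=O)Cc1c(Cc2ccc(OCc3ccccc3)c(OCc3ccccc3)c2)c(OCc2ccccc2)cc2c(OC)c(OCc3ccccc3)c(OC)cc12 | intermediate
19 | 5-hydroxy-4-Np-cyclohexane-1,3-dione (diastereomer mixture, not isolated) | O=C1CC(=O)C(c2c(Cc3ccc(OCc4ccccc4)c(OCc4ccccc4)c3)c(OCc3ccccc3)cc3c(OC)c(OCc4ccccc4)c(OC)cc23)C(O)C1 | intermediate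
20 | 4-Np-benzene-1,3-diol | Oc1ccc(-c2c(Cc3ccc(OCc4ccccc4)c(OCc4ccccc4)c3)c(OCc3ccccc3)cc3c(OC)c(OCc4ccccc4)c(OC)cc23)c(O)c1 | intermediate
21 | 5-(benzyloxy)-2-Np-phenol | Oc1cc(OCc2ccccc2)ccc1-c1c(Cc2ccc(OCc3ccccc3)c(OCc3ccccc3)c2)c(OCc2ccccc2)cc2c(OC)c(OCc3ccccc3)c(OC)cc12 | intermediate
22 | 4-(benzyloxy)-2-methoxy-1-Np-benzene | COc1cc(OCc2ccccc2)ccc1-c1c(Cc2ccc(OCc3ccccc3)c(OCc3ccccc3)c2)c(OCc2ccccc2)cc2c(OC)c(OCc3ccccc3)c(OC)cc12 | intermediate
23 | 2-(3,4-dihydroxybenzyl)-1-(4-hydroxy-2-methoxyphenyl)-5,7-dimethoxynaphthalene-3,6-diol | COc1cc(O)ccc1-c1c(Cc2ccc(O)c(O)c2)c(O)cc2c(OC)c(O)c(OC)cc12 | target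

Total steps: 15. Longest linear sequence: 14 steps (steps 1–4, then 6–15).

**Steps most likely to fail**

Step 12. The opened tricarbonyl chain may be cut by hydroxide in a retro-Claisen fragmentation, or it may simply re-close to the pyranone because the crowded naphthylmethyl carbon enolises too slowly. The fallback sets out from enol ether 16, before the pyranone is made, and uses no hydroxide. Compound 16 is treated with KN(SiMe3)2 (3 equiv) in THF/DMPU from −78 °C to rt to give its dianion. The naphthylmethyl carbanion should add to the methoxy-bearing alkene carbon and expel methoxide, an intramolecular addition–elimination of vinylogous Claisen type that forms the same C1'–C6' bond and the same ring. Tautomerisation on acidic work-up should give resorcinol 20, where the route is rejoined. New compounds on this path: none F0.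

Step 7. The electron-rich dibenzyloxybenzyl ring may close onto either ketone in a five-membered (indene) mode and compete with the six-membered closure by ring A. The fallback sets out from chloride 7 and blocks and deactivates that ring with bromine. NBS in MeCN should brominate para to one benzyloxy group to give 4,5-bis(benzyloxy)-2-bromobenzyl chloride F1. Alkylation of the dianion of 6 with it gives methyl 5-[4,5-bis(benzyloxy)-2-bromophenyl]-3-oxopentanoate F2. Acylation of the dianion of that ester with 5 gives methyl 4-[4,5-bis(benzyloxy)-2-bromobenzyl]-6-[2,4-dimethoxy-3-(methoxymethoxy)phenyl]-3,5-dioxohexanoate F3. The acid sequence of step 7 then leads, through methyl 4-[4,5-bis(benzyloxy)-2-bromobenzyl]-6-(3-hydroxy-2,4-dimethoxyphenyl)-3,5-dioxohexanoate F4 (not isolated), to methyl 2-{2-[4,5-bis(benzyloxy)-2-bromobenzyl]-3,6-dihydroxy-5,7-dimethoxynaphthalen-1-yl}acetate F5. Reductive removal of the bromine with HCO2Na and catalytic Pd(PPh3)4 in DMF at 90 °C, which leaves benzyl ethers alone, returns to the route at 11.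

Step 6. The acidic CH2 of the arylacetamide may transfer a proton to the hindered secondary carbanion, so that both partners are recovered instead of coupled. The fallback sets out from 5 and 6 and reverses the order of the two bond formations. The unbranched dianion of 6, a primary carbanion, is acylated by 5 to methyl 6-[2,4-dimethoxy-3-(methoxymethoxy)phenyl]-3,5-dioxohexanoate F6. Its β-diketonate, formed with K2CO3 and catalytic NaI in acetone, is then C-benzylated at C4 with 7, the most acidic site carrying the charge under one equivalent of weak base. This comes back to the route at 9.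

**Further compounds**
F0 | step 12 | none | none
F1 | step 7 | 4,5-bis(benzyloxy)-2-bromobenzyl chloride | ClCc1cc(OCc2ccccc2)c(OCc2ccccc2)cc1Br
F2 | step 7 | methyl 5-[4,5-bis(benzyloxy)-2-bromophenyl]-3-oxopentanoate | COC(=O)CC(=O)CCc1cc(OCc2ccccc2)c(OCc2ccccc2)cc1Br
F3 | step 7 | methyl 4-[4,5-bis(benzyloxy)-2-bromobenzyl]-6-[2,4-dimethoxy-3-(methoxymethoxy)phenyl]-3,5-dioxohexanoate | COC(=O)CC(=O)C(Cc1cc(OCc2ccccc2)c(OCc2ccccc2)cc1Br)C(=O)Cc1ccc(OC)c(OCOC)c1OC
F4 | step 7 | methyl 4-[4,5-bis(benzyloxy)-2-bromobenzyl]-6-(3-hydroxy-2,4-dimethoxyphenyl)-3,5-dioxohexanoate | COC(=O)CC(=O)C(Cc1cc(OCc2ccccc2)c(OCc2ccccc2)cc1Br)C(=O)Cc1ccc(OC)c(O)c1OC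
F5 | step 7 | methyl 2-{2-[4,5-bis(benzyloxy)-2-bromobenzyl]-3,6-dihydroxy-5,7-dimethoxynaphthalen-1-yl}acetate | COC(=O)Cc1c(Cc2cc(OCc3ccccc3)c(OCc3ccccc3)cc2Br)c(O)cc2c(OC)c(O)c(OC)cc12
F6 | step 6 | methyl 6-[2,4-dimethoxy-3-(methoxymethoxy)phenyl]-3,5-dioxohexanoate | COC(=O)CC(=O)CC(=O)Cc1ccc(OC)c(OCOC)c1OC
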